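## Structural features

The target 17 is one cyclohexene ring carrying a linear C10 chain. With the ring numbered C1 (alkynyl-bearing sp2 carbon), C2 (olefinic CH), C3 (OAc), C4 (OMe), C5 and C6 (OH), the four sp3 ring carbons are contiguous oxygenated stereocentres (C3 S, C4 R, C5 S, C6 S). The C3 and C4 oxygens are cis to each other, the C5 and C6 hydroxyls are cis to each other, and the two pairs lie on opposite faces (C4/C5 trans), the conduritol E pattern. The chain is joined to C1 through an alkyne that is conjugated with a 1,1-disubstituted olefin; one methylene separates this enyne from an (E)-olefin that ends in a tertiary allylic alcohol, so the chain has one geometric element and no stereocentre. Fragile points are the allylic acetate at C3 (ionisable by zerovalent palladium, cleaved or shifted by base), the tertiary allylic alcohol (ionises and dehydrates in acid), the skipped diene (can move into conjugation) and the cross-conjugated dienyne. The real difficulty is the set of four different oxygen functions on four adjacent stereocentres, in an absolute configuration that mirrors the one reached directly by microbial dioxygenation of a monohalobenzene. The key step exploits the cis C5,C6-diol next to sp2 carbon C1: this is the pattern of an arene cis-dihydrodiol whose halogen-bearing carbon becomes C1 and whose remaining diene (C1=C2, C3=C4) supplies the ring olefin and the site of the second cis-diol. A para iodine serves as a removable control element that turns the enzyme towards the required antipode.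

## Logic of the disconnections

17 ⇒ 9 + 16. The C1–C(sp) bond is cut because it is the only bond that joins two fragments without touching a stereocentre. This separates a C6 ring halide that holds all four stereocentres and all ring oxygens in their final state from an achiral C10 enyne. The forward coupling must tolerate a free diol, a tertiary alcohol and an allylic acetate, and must insert into C1–Br faster than it ionises the C3–O bond.

9 ⇒ 8 ⇒ 7 ⇒ 6. The ketal C–O bonds at C5/C6 are restored, and the O–CH3 bond at C4 and the O–acyl bond at C3 are removed. The ketal hides the C5/C6 pair while C3–OH and C4–OH are told apart by their intrinsic reactivity, so no further protecting group is needed. The simplification is a diol with only two free hydroxyls. The demands are acylation at the allylic C3–OH only, methylation at C4 without an alkoxide (no acyl shift), and ketal hydrolysis that spares the acetate; hydrolysis is placed before the coupling so that the acid-labile chain never meets acid.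

6 ⇒ 5. The C3–O and C4–O bonds are cut together, since a cis-diol anti to an existing cis-diol is the mark of a face-selective syn-dihydroxylation of a cyclic diene. Two stereocentres disappear. The forward step must choose the unhalogenated C3=C4 bond and the face opposite the ketal.

5 ⇒ 4 ⇒ 2. The C4–H bond is exchanged for C4–I and the ketal is removed. Iodine is a traceless control element whose only task is to steer the enzymatic step. The precursor becomes the dihydrodiol of a para-dihalobenzene. The forward reduction must cleave C–I and leave C–Br and the diene alone.

2 ⇒ 1. The C5–O and C6–O bonds are cut (key step). The last two stereocentres vanish and a commercial arene is reached in one step. The forward step must select one of the two enantiotopic faces of the arene C5–C6 bond.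

16 ⇒ 15 ⇒ 13 + 14. The C(sp)–C(sp2) bond of the chain is cut after capping the alkyne terminus with silicon. This gives a two-carbon alkyne unit and a C8 bromodiene. The coupling must stop at mono-substitution and must not conjugate the skipped diene.

13 ⇒ 11 + 12. The allyl–alkenyl C(sp3)–C(sp2) bond is cut. Both ends of the 2-bromoallyl unit are CH2, so no regiochemical question arises, and the (E) geometry is carried in from the alkenyl partner. The forward step must react at the allylic C–Br bond of 12 and not at its alkenyl C–Br bond.

11 ⇒ 10. The C–B bond is cut; syn addition of boron and hydrogen across the terminal alkyne fixes the (E) olefin. The demand is terminal regioselectivity in the presence of the free tertiary hydroxyl.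

## Other disconnections considered

Alternative 1: The cut removes both C–O bonds of an oxirane across C4–C5 and raises C3 and C6 to the ketal and ketone levels. The ring then becomes the cross-conjugated dienone A2, which already carries the whole chain at C1.
- Forward key step: Weitz–Scheffer-type epoxidation of A2 with tert-butyl hydroperoxide and NaOH under a cinchonidine- or cinchonine-derived N-benzylammonium phase-transfer catalyst (the one giving A1). The hydroperoxide anion would add to the unsubstituted C4=C5 enone inside the chiral ion pair and close to epoxide A1, setting C4 and C5.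
- In its favour: A2 should lie only a few steps from a commercial phenol and 16. The absolute configuration is reagent-controlled, and the pseudoenantiomeric catalyst would give the other antipode. Anti opening of the oxirane at C4 by methanol would give the trans C4-OMe/C5-OH relationship of 17 directly.
- Against it here: A1 fixes only two of the four stereocentres. C6 and C3 would need two separate carbonyl reductions, each with a 1,2-cis outcome. The methanolysis must choose C4 (next to the ketal) over C5 (next to the ketone). Three secondary hydroxyls must then be told apart for one acetylation. The base- and peroxide-sensitive dienyne chain is carried through all of this.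
- Comparison, structure: both plans start from a flat C6 ring, but the chosen plan keeps a halogen at C1 so the fragile chain is attached last.
- Comparison, mechanism: the chosen plan makes all four C–O stereocentres by two syn-dihydroxylations and no carbonyl chemistry; the alternative needs an epoxidation, a regioselective SN2 opening and two hydride additions.
- Comparison, step economy: the alternative is the equal or the better as far as A1 (about three steps against four to reach 6), but is expected to lose that lead afterwards and to end near or above eight linear steps.
- Where it is better: its enantioselectivity does not depend on an enzyme telling bromine from iodine, and it needs no fermentation equipment.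

Alternative 2: The cut is the ring olefin C1=C2. This opens the carbocycle to the carbohydrate-derived acyclic 1,7-diene A4, whose vinyl carbon becomes C2 and whose 1,1-disubstituted olefin carbon becomes C1. The first chain carbon, C7, is present only as a p-methoxybenzyl-protected hydroxymethyl group.
- Forward key step: ring-closing metathesis of A4 with the second-generation Grubbs catalyst, releasing ethylene and giving the trisubstituted cyclohexene A3.
- In its favour: six-membered ring closure by metathesis is dependable even for a trisubstituted olefin. The C3–C5 stereocentres come from the chiral pool. The C4 methyl ether is installed while C4–OH is the only free hydroxyl.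
- Where it is better: certainty of the enantiomeric series and unambiguous placement of the methyl ether.
- Against it here: C1 ends with a CH2O group, not the alkyne. Ether cleavage, oxidation to the enal, base-mediated one-carbon homologation on a conjugate acceptor and a Sonogashira coupling with 13 must follow. The two identical triethylsilyl ethers at C3 and C5 do not single out the acetate site, so a selective acylation among C3–OH, C5–OH and C6–OH is still unsolved. The C6 carbinol needs a diastereoselective alkenylmetal addition to a sugar aldehyde.
- Comparison, structure: the ring is built last from a long protected chain, whereas the chosen plan starts from the intact ring with its coupling handle.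
- Comparison, mechanism: a metallacyclobutane sequence forms one C=C bond and no stereocentre, whereas the dioxygenase forms two C–O bonds and two stereocentres at once.
- Comparison, step economy: many protecting-group operations before A4 and at least five steps after A3 should make it about twice as long as the chosen eight-step sequence.
- Equal point: in both plans the central catalytic step is well-established chemistry.

Alternative 3: The cut is the C2–C3 bond, traced to an intramolecular aldol between the former C6 and C1 of a hexopyranoside. The precursor is the D-galactose-derived 6-deoxyhex-5-enopyranoside A6, with the 2-O-methyl ether and the 3,4-O-isopropylidene group in place.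
- Forward key step: Ferrier carbocyclization. Catalytic Hg(OCOCF3)2 in aqueous acetone would hydroxymercurate the enol ether, the hemiacetal would open to a mercurated keto aldehyde, and aldol closure would give the 2-deoxyinosose A5 with a new carbinol at C3.
- In its favour: galactose supplies C4, C5 and C6 in the correct relative and absolute configuration. The aldol normally places the new hydroxyl trans to the oxygen two carbons away (C5–O), as 17 requires. A5 has exactly one free hydroxyl, the one to be acetylated.
- Where it is better: the built-in differentiation of the four oxygens (the chosen plan relies on the different reactivity of two secondary hydroxyls) and the certainty of absolute configuration.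
- Against it here: a divalent mercury salt is a poor choice on safety grounds. C1 is a ketone and C2 a methylene, so the substituted C1=C2 olefin needs regioselective enolisation towards C2 and triflation in a β-oxygenated ketone prone to E1cB loss of the C3 oxygen, with enolisation towards C6 as a second leak.
- Equal point: the alkenyl triflate would meet the same hazard of an allylic acetate under zerovalent palladium as the chosen route.
- Comparison, structure: the sugar route delivers the oxygen pattern but lacks the sp2 handle; the arene route delivers the handle but must sort the oxygens.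
- Comparison, mechanism: an aldol ring closure sets one stereocentre under substrate control, whereas the enzymatic step sets two under catalyst control and closes no ring.
- Comparison, step economy: about five steps to A6, the carbocyclization and four or five more give ten or eleven linear steps against eight.

Key step: step 1

Assumptions (remarks on the chemistry):
- Ring atoms of all intermediates are referred to by the numbering of 17 (C1 to C6 as above).
- In step 1 the two reducing equivalents reach the enzyme as NADH, which the cells regenerate by oxidising the glucose co-substrate; this is taken as complete oxidation to carbon dioxide.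
- The configuration of 2, (1S,2R), and that of 17 were rederived from the structures and agree: the C5 and C6 oxygens of 2 lie on the face they occupy in 17.

## Route

Step 1
Reactants: 1 1-bromo-4-iodobenzene
Product: 2 (1S,2R)-3-bromo-6-iodocyclohexa-3,5-diene-1,2-diol
Conditions: Pseudomonas putida UV4 whole cells (toluene dioxygenase), glucose, air, phosphate buffer pH 7.2, 30 °C; EtOAc extraction; recrystallisation
Reagents that add atoms: dioxygen, O=O
Why: Toluene dioxygenase is a Rieske non-heme iron dioxygenase: electrons from NADH pass through a reductase and a ferredoxin to the [2Fe-2S] cluster and on to the mononuclear ferrous iron, where O2 is bound and reduced to a ferric (hydro)peroxo species that delivers both oxygen atoms to the same face of one arene C=C bond. The closest known reaction type is the whole-cell cis-dihydroxylation of monohalobenzenes and of para-substituted iodobenzenes by the same blocked mutant, which lacks the cis-diol dehydrogenase so that the diol accumulates. No ring is closed; the six-membered ring is kept and only loses its aromaticity. In a para-dihalobenzene each of the two bonds C2–C3 and C5–C6 is flanked by both halogens, so only one constitution can form and the enzyme chooses between enantiomers, not regioisomers. Both new stereocentres (C5 and C6) are set by the active site, which seats the larger substituent in its hydrophobic pocket and oxidises the bond on one fixed side of it; with iodine in that pocket the diol has the (1S,2R) configuration of 2, the mirror-image sense of what a lone bromine would direct. The selectivity needed is therefore recognition of iodine over bromine, secured only by the larger radius and polarisability of iodine; because that difference is small, recrystallisation of the crystalline diol is planned as enrichment. The two electron-withdrawing halogens should also slow acid-catalysed dehydration of 2 to a phenol, which makes isolation practical.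

Step 2
Reactants: 2 (1S,2R)-3-bromo-6-iodocyclohexa-3,5-diene-1,2-diol; 3 2,2-dimethoxypropane
Product: 4 (3aR,7aS)-4-bromo-7-iodo-2,2-dimethyl-3a,7a-dihydro-1,3-benzodioxole
Conditions: 3 (excess), p-TsOH·H2O (cat.), acetone, 0 °C to rt; Et3N quench
Reagents that add atoms: none
Why: Acid-catalysed transketalisation of a cis-1,2-diol gives the strain-free cis-fused dioxolane without touching a stereocentre; the two halogens disfavour aromatisation during the brief acid exposure.

Step 3
Reactants: 4 (3aR,7aS)-4-bromo-7-iodo-2,2-dimethyl-3a,7a-dihydro-1,3-benzodioxole
Product: 5 (3aR,7aR)-4-bromo-2,2-dimethyl-3a,7a-dihydro-1,3-benzodioxole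
Conditions: Pd(PPh3)4 (3 mol%), HCO2H (1.1 equiv), Et3N (1.5 equiv), DMF, 25 °C; used at once
Reagents that add atoms: none
Why: Palladium-catalysed formate hydrogenolysis of an alkenyl halide: zerovalent palladium inserts into the weaker C–I bond far faster than into C–Br at room temperature, formate exchange and decarboxylation give a palladium hydride, and reductive elimination leaves C4–H with the diene and both stereocentres untouched. Diene 5 is prone to Diels–Alder dimerisation and is carried on without storage.

Step 4
Reactants: 5 (3aR,7aR)-4-bromo-2,2-dimethyl-3a,7a-dihydro-1,3-benzodioxole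
Product: 6 (3aR,4S,5S,7aR)-7-bromo-2,2-dimethyl-3a,4,5,7a-tetrahydro-1,3-benzodioxole-4,5-diol
Conditions: OsO4 (2 mol%), NMO (1.3 equiv), acetone/H2O (4:1), 0 °C to rt
Reagents that add atoms: N-methylmorpholine N-oxide, C[N+]1([O-])CCOCC1; water, O; both oxygens delivered through catalytic osmium tetroxide, O=[Os](=O)(=O)=O
Why: Upjohn dihydroxylation; OsO4 selects the electron-richer, unhalogenated C3=C4 bond and adds in a concerted [3+2] manner from the face opposite the cis-fused ketal, so C3 and C4 are set syn to each other and anti to C5/C6 by substrate control.

Step 5
Reactants: 6 (3aR,4S,5S,7aR)-7-bromo-2,2-dimethyl-3a,4,5,7a-tetrahydro-1,3-benzodioxole-4,5-diol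
Product: 7 (3aR,4S,5S,7aR)-7-bromo-4-hydroxy-2,2-dimethyl-3a,4,5,7a-tetrahydro-1,3-benzodioxol-5-yl acetate
Conditions: AcCl (1.05 equiv), 2,4,6-collidine, CH2Cl2, −78 to −40 °C
Reagents that add atoms: acetyl chloride, CC(=O)Cl
Why: Kinetic monoacylation: the allylic C3–OH is flanked by an sp2 CH and is remote from the ketal, whereas C4–OH sits between two oxygenated carbons, so one equivalent of acyl chloride with a hindered base at low temperature should acylate C3–O; no alkoxide is formed, which keeps acyl migration slow.

Step 6
Reactants: 7 (3aR,4S,5S,7aR)-7-bromo-4-hydroxy-2,2-dimethyl-3a,4,5,7a-tetrahydro-1,3-benzodioxol-5-yl acetate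
Product: 8 (3aR,4S,5S,7aR)-7-bromo-4-methoxy-2,2-dimethyl-3a,4,5,7a-tetrahydro-1,3-benzodioxol-5-yl acetate
Conditions: Me3OBF4 (3 equiv), 1,8-bis(dimethylamino)naphthalene (3.5 equiv), 4 Å MS, CH2Cl2, 0 °C to rt
Reagents that add atoms: trimethyloxonium tetrafluoroborate, C[O+](C)C.F[B-](F)(F)F
Why: O-Methylation with Meerwein's salt buffered by a non-nucleophilic base goes through the neutral alcohol and so avoids the alkoxide that would trigger acetyl migration; acetate, ketal and alkenyl bromide are inert to the oxonium salt.

Step 7
Reactants: 8 (3aR,4S,5S,7aR)-7-bromo-4-methoxy-2,2-dimethyl-3a,4,5,7a-tetrahydro-1,3-benzodioxol-5-yl acetate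
Product: 9 (1S,4R,5S,6R)-3-bromo-4,5-dihydroxy-6-methoxycyclohex-2-en-1-yl acetate
Conditions: AcOH/H2O (4:1), 60 °C
Reagents that add atoms: none
Why: Acid-catalysed hydrolysis of the cis-fused isopropylidene ketal; the C4 methyl ether blocks any acetyl shift from C3, and placing this step before the coupling keeps the acid-labile tertiary allylic alcohol and enyne away from acid.

Step 8
Reactants: 10 2-methylbut-3-yn-2-ol
Product: 11 (3E)-2-methyl-4-(4,4,5,5-tetramethyl-1,3,2-dioxaborolan-2-yl)but-3-en-2-ol
Conditions: B2pin2 (1.1 equiv), CuCl (5 mol%), Xantphos (5 mol%), NaOt-Bu (10 mol%), MeOH (2 equiv), THF, rt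
Reagents that add atoms: bis(pinacolato)diboron, CC1(C)OB(OC1(C)C)B1OC(C)(C)C(C)(C)O1
Why: Copper-catalysed formal hydroboration: a Cu–Bpin species adds syn across the terminal alkyne with boron at the terminal carbon, and methanol protonates the alkenylcopper to give the (E)-alkenylboronate; the free tertiary hydroxyl is tolerated.

Step 9
Reactants: 11 (3E)-2-methyl-4-(4,4,5,5-tetramethyl-1,3,2-dioxaborolan-2-yl)but-3-en-2-ol; 12 2,3-dibromopropene
Product: 13 (3E)-6-bromo-2-methylhepta-3,6-dien-2-ol
Conditions: 12 (2 equiv), Pd(PPh3)4 (3 mol%), K2CO3 (2 equiv), THF/H2O (5:1), 50 °C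
Reagents that add atoms: none
Why: Suzuki–Miyaura allyl–alkenyl coupling: zerovalent palladium ionises the allylic C–Br bond of 12 much faster than it inserts into the alkenyl C–Br bond, both ends of the 2-bromoallyl unit are CH2 so either site of attack gives the same skipped diene, and the alkenyl group is transferred with retention of the (E) geometry.

Step 10
Reactants: 13 (3E)-6-bromo-2-methylhepta-3,6-dien-2-ol; 14 ethynyltrimethylsilane
Product: 15 (3E)-2-methyl-6-methylidene-8-(trimethylsilyl)oct-3-en-7-yn-2-ol
Conditions: 14 (1.5 equiv), PdCl2(PPh3)2 (3 mol%), CuI (5 mol%), Et3N, THF, 40 °C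
Reagents that add atoms: none
Why: Sonogashira coupling of the 1,1-disubstituted alkenyl bromide with a silyl-capped alkyne; the silyl group prevents double coupling and the tertiary amine is too weak a base to move the skipped diene into conjugation.

Step 11
Reactants: 15 (3E)-2-methyl-6-methylidene-8-(trimethylsilyl)oct-3-en-7-yn-2-ol
Product: 16 (3E)-2-methyl-6-methylideneoct-3-en-7-yn-2-ol
Conditions: K2CO3 (0.2 equiv), MeOH, rt
Reagents that add atoms: none
Why: Base-catalysed methanolysis of the C(sp)–Si bond through a pentacoordinate silicate that expels the acetylide; nothing else in 15 is base-sensitive.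

Step 12
Reactants: 9 (1S,4R,5S,6R)-3-bromo-4,5-dihydroxy-6-methoxycyclohex-2-en-1-yl acetate; 16 (3E)-2-methyl-6-methylideneoct-3-en-7-yn-2-ol
Product: 17 (1S,4S,5S,6R)-4,5-dihydroxy-3-[(5E)-7-hydroxy-7-methyl-3-methylideneoct-5-en-1-yn-1-yl]-6-methoxycyclohex-2-en-1-yl acetate
Conditions: 16 (1.3 equiv), Pd(PPh3)4 (5 mol%), CuI (10 mol%), Et3N (3 equiv), DMF, 40 °C, degassed
Reagents that add atoms: none
Why: Sonogashira coupling joins C1 to the alkyne terminus by oxidative addition into the alkenyl C–Br bond, transmetalation from the copper acetylide and reductive elimination, touching no stereocentre. A tertiary amine is used because it neither aminolyses the acetate nor acts as a nucleophile towards any allylpalladium species that the allylic acetate might form.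

## Compound list

1 | 1-bromo-4-iodobenzene | Brc1ccc(I)cc1 | starting material
2 | (1S,2R)-3-bromo-6-iodocyclohexa-3,5-diene-1,2-diol | BrC1=CC=C(I)[C@@H](O)[C@H]1O | intermediate
3 | 2,2-dimethoxypropane | COC(C)(C)OC | starting material
4 | (3aR,7aS)-4-bromo-7-iodo-2,2-dimethyl-3a,7a-dihydro-1,3-benzodioxole | BrC1=CC=C(I)[C@H]2OC(C)(C)O[C@@H]12 | intermediate
5 | (3aR,7aR)-4-bromo-2,2-dimethyl-3a,7a-dihydro-1,3-benzodioxole | BrC1=CC=C[C@H]2OC(C)(C)O[C@@H]12 | intermediate
6 | (3aR,4S,5S,7aR)-7-bromo-2,2-dimethyl-3a,4,5,7a-tetrahydro-1,3-benzodioxole-4,5-diol | BrC1=C[C@H](O)[C@H](O)[C@H]2OC(C)(C)O[C@@H]12 | intermediate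
7 | (3aR,4S,5S,7aR)-7-bromo-4-hydroxy-2,2-dimethyl-3a,4,5,7a-tetrahydro-1,3-benzodioxol-5-yl acetate | BrC1=C[C@H](OC(C)=O)[C@H](O)[C@H]2OC(C)(C)O[C@@H]12 | intermediate
8 | (3aR,4S,5S,7aR)-7-bromo-4-methoxy-2,2-dimethyl-3a,4,5,7a-tetrahydro-1,3-benzodioxol-5-yl acetate | BrC1=C[C@H](OC(C)=O)[C@H](OC)[C@H]2OC(C)(C)O[C@@H]12 | intermediate
9 | (1S,4R,5S,6R)-3-bromo-4,5-dihydroxy-6-methoxycyclohex-2-en-1-yl acetate | BrC1=C[C@H](OC(C)=O)[C@H](OC)[C@@H](O)[C@H]1O | intermediate
10 | 2-methylbut-3-yn-2-ol | CC(C)(O)C#C | starting material
11 | (3E)-2-methyl-4-(4,4,5,5-tetramethyl-1,3,2-dioxaborolan-2-yl)but-3-en-2-ol | CC(C)(O)/C=C/B1OC(C)(C)C(C)(C)O1 | intermediate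
12 | 2,3-dibromopropene | C=C(Br)CBr | starting material
13 | (3E)-6-bromo-2-methylhepta-3,6-dien-2-ol | C=C(Br)C/C=C/C(C)(C)O | intermediate
14 | ethynyltrimethylsilane | C#C[Si](C)(C)C | starting material
15 | (3E)-2-methyl-6-methylidene-8-(trimethylsilyl)oct-3-en-7-yn-2-ol | C=C(C#C[Si](C)(C)C)C/C=C/C(C)(C)O | intermediate
16 | (3E)-2-methyl-6-methylideneoct-3-en-7-yn-2-ol | C=C(C#C)C/C=C/C(C)(C)O | intermediate
17 | (1S,4S,5S,6R)-4,5-dihydroxy-3-[(5E)-7-hydroxy-7-methyl-3-methylideneoct-5-en-1-yn-1-yl]-6-methoxycyclohex-2-en-1-yl acetate | C=C(C#CC1=C[C@H](OC(C)=O)[C@H](OC)[C@@H](O)[C@H]1O)C/C=C/C(C)(C)O | target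

## Step count and least certain steps

Total step count: 12. Longest linear sequence: 8 (steps 1 to 7, then 12). The side chain takes 4 steps (8 to 11).

Key step, step 1. The most likely failure is incomplete discrimination between the two halogens in the active site, that is low enantiofacial selectivity, because bromine and iodine differ little in size. A second concern is slow turnover of a solid, poorly water-soluble dihaloarene. Recrystallisation of 2 is the first remedy. The fallback replaces enrichment by crystallisation with enantiomer-selective destruction of the unwanted antipode. It sets out from 2 of insufficient purity: the C–I bond of the free diol is cleaved as in step 3 (Pd(PPh3)4, HCO2H, Et3N) to give scalemic (1R,2R)-3-bromocyclohexa-3,5-diene-1,2-diol F1. This is incubated with cells that express a cis-dihydrodiol dehydrogenase chosen by screening to oxidise preferentially the (1S,2S) antipode to the catechol (removed by a dilute base wash). Ketalisation of the enriched F1 with 3 (p-TsOH, acetone) rejoins the route at 5.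

Step 3. The likely failures are loss of chemoselectivity (competing C–Br reduction or palladium hydride addition to the diene) and Diels–Alder dimerisation of the product during a slow reaction. The fallback avoids palladium hydride: it sets out from 4, which is treated with i-PrMgCl·LiCl in THF at −40 °C for iodine–magnesium exchange, selective for the C–I bond. The resulting chloro[(3aS,7aR)-7-bromo-2,2-dimethyl-3a,7a-dihydro-1,3-benzodioxol-4-yl]magnesium F2 is protonated with methanol at low temperature and rejoins the route at 5.

Step 5 (and with it step 6). The likely failures are poor site selectivity between the two secondary hydroxyls and acetyl migration from C3–O to C4–O during the methylation. The fallback uses a temporary silyl group and sets out from 6: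
- TBSCl and imidazole in DMF at 0 °C should silylate the less hindered allylic hydroxyl to give (3aR,4R,5S,7aR)-7-bromo-5-[(tert-butyldimethylsilyl)oxy]-2,2-dimethyl-3a,4,5,7a-tetrahydro-1,3-benzodioxol-4-ol F3.
- Me3OBF4 with 1,8-bis(dimethylamino)naphthalene (no alkoxide, hence no silyl shift) gives tert-butyl{[(3aR,4R,5S,7aR)-7-bromo-4-methoxy-2,2-dimethyl-3a,4,5,7a-tetrahydro-1,3-benzodioxol-5-yl]oxy}dimethylsilane F4.
- TBAF in THF gives (3aR,4S,5S,7aR)-7-bromo-4-methoxy-2,2-dimethyl-3a,4,5,7a-tetrahydro-1,3-benzodioxol-5-ol F5.
- Ac2O, pyridine and catalytic DMAP then rejoin the route at 8.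

Step 9. The likely failures are competing oxidative addition at the alkenyl C–Br bond (double coupling), base-induced dehydrobromination of 12, and isomerisation of the skipped diene. The fallback forms the (E)-olefin by metathesis and sets out from 12: vinylmagnesium bromide with catalytic CuI in THF at −20 °C gives 2-bromopenta-1,4-diene F6. Cross-metathesis of F6 with an excess of 2-methylbut-3-en-2-ol and the second-generation Grubbs catalyst in CH2Cl2 at 40 °C should leave the hindered 2-bromoalkene untouched and rejoin the route at 13.

Step 12. The likely failure is ionisation of the allylic C3 acetate by zerovalent palladium in competition with oxidative addition into C1–Br, leading to substitution, elimination or epimerisation at C3. Oxidative homocoupling of 16 is a lesser concern. The fallback moves the coupling ahead of the acylation and sets out from 6: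
- Sonogashira coupling of 6 with 16 (Pd(PPh3)4, CuI, Et3N, DMF) gives (3aR,4S,5S,7aS)-7-[(5E)-7-hydroxy-7-methyl-3-methylideneoct-5-en-1-yn-1-yl]-2,2-dimethyl-3a,4,5,7a-tetrahydro-1,3-benzodioxole-4,5-diol F7.
- AcCl and 2,4,6-collidine at −78 °C (tertiary hydroxyl inert) give (3aR,4S,5S,7aS)-4-hydroxy-7-[(5E)-7-hydroxy-7-methyl-3-methylideneoct-5-en-1-yn-1-yl]-2,2-dimethyl-3a,4,5,7a-tetrahydro-1,3-benzodioxol-5-yl acetate F8.
- Me3OBF4 with 1,8-bis(dimethylamino)naphthalene, where the secondary hydroxyl should react ahead of the hindered tertiary one, gives (3aS,4S,5S,7aS)-7-[(5E)-7-hydroxy-7-methyl-3-methylideneoct-5-en-1-yn-1-yl]-4-methoxy-2,2-dimethyl-3a,4,5,7a-tetrahydro-1,3-benzodioxol-5-yl acetate F9.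
- Brief treatment with AcOH/H2O at 40 °C rejoins the route at 17.

## Further compounds

F1 | step 1 | (1R,2R)-3-bromocyclohexa-3,5-diene-1,2-diol | BrC1=CC=C[C@@H](O)[C@H]1O
F2 | step 3 | chloro[(3aS,7aR)-7-bromo-2,2-dimethyl-3a,7a-dihydro-1,3-benzodioxol-4-yl]magnesium | BrC1=CC=C([Mg]Cl)[C@H]2OC(C)(C)O[C@@H]12
F3 | step 5 | (3aR,4R,5S,7aR)-7-bromo-5-[(tert-butyldimethylsilyl)oxy]-2,2-dimethyl-3a,4,5,7a-tetrahydro-1,3-benzodioxol-4-ol | BrC1=C[C@H](O[Si](C)(C)C(C)(C)C)[C@H](O)[C@H]2OC(C)(C)O[C@@H]12
F4 | step 5 | tert-butyl{[(3aR,4R,5S,7aR)-7-bromo-4-methoxy-2,2-dimethyl-3a,4,5,7a-tetrahydro-1,3-benzodioxol-5-yl]oxy}dimethylsilane | BrC1=C[C@H](O[Si](C)(C)C(C)(C)C)[C@H](OC)[C@H]2OC(C)(C)O[C@@H]12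
F5 | step 5 | (3aR,4S,5S,7aR)-7-bromo-4-methoxy-2,2-dimethyl-3a,4,5,7a-tetrahydro-1,3-benzodioxol-5-ol | BrC1=C[C@H](O)[C@H](OC)[C@H]2OC(C)(C)O[C@@H]12
F6 | step 9 | 2-bromopenta-1,4-diene | C=CCC(Br)=C
F7 | step 12 | (3aR,4S,5S,7aS)-7-[(5E)-7-hydroxy-7-methyl-3-methylideneoct-5-en-1-yn-1-yl]-2,2-dimethyl-3a,4,5,7a-tetrahydro-1,3-benzodioxole-4,5-diol | C=C(C#CC1=C[C@H](O)[C@H](O)[C@H]2OC(C)(C)O[C@@H]12)C/C=C/C(C)(C)O
F8 | step 12 | (3aR,4S,5S,7aS)-4-hydroxy-7-[(5E)-7-hydroxy-7-methyl-3-methylideneoct-5-en-1-yn-1-yl]-2,2-dimethyl-3a,4,5,7a-tetrahydro-1,3-benzodioxol-5-yl acetate | C=C(C#CC1=C[C@H](OC(C)=O)[C@H](O)[C@H]2OC(C)(C)O[C@@H]12)C/C=C/C(C)(C)O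
F9 | step 12 | (3aS,4S,5S,7aS)-7-[(5E)-7-hydroxy-7-methyl-3-methylideneoct-5-en-1-yn-1-yl]-4-methoxy-2,2-dimethyl-3a,4,5,7a-tetrahydro-1,3-benzodioxol-5-yl acetate | C=C(C#CC1=C[C@H](OC(C)=O)[C@H](OC)[C@H]2OC(C)(C)O[C@@H]12)C/C=C/C(C)(C)O
A1 | alternative 1 | (1R,6S)-3-[(5E)-7-hydroxy-7-methyl-3-methylideneoct-5-en-1-yn-1-yl]-5,5-dimethoxy-7-oxabicyclo[4.1.0]hept-3-en-2-one | C=C(C#CC1=CC(OC)(OC)[C@@H]2[C@@H](O2)C1=O)C/C=C/C(C)(C)O
A2 | alternative 1 | 2-[(5E)-7-hydroxy-7-methyl-3-methylideneoct-5-en-1-yn-1-yl]-4,4-dimethoxycyclohexa-2,5-dien-1-one | C=C(C#CC1=CC(OC)(OC)C=CC1=O)C/C=C/C(C)(C)O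
A3 | alternative 2 | (1S,4S,5S,6S)-5-methoxy-2-{[(4-methoxyphenyl)methoxy]methyl}-4,6-bis[(triethylsilyl)oxy]cyclohex-2-en-1-ol | COc1ccc(COCC2=C[C@H](O[Si](CC)(CC)CC)[C@H](OC)[C@@H](O[Si](CC)(CC)CC)[C@H]2O)cc1
A4 | alternative 2 | 5-methoxy-2-{[(4-methoxyphenyl)methoxy]methyl}-4,6-bis[(triethylsilyl)oxy]octa-1,7-dien-3-ol, configured at its four oxygenated carbons as in A3 | C=C[C@H](O[Si](CC)(CC)CC)[C@H](OC)[C@@H](O[Si](CC)(CC)CC)[C@@H](O)C(=C)COCc1ccc(OC)cc1
A5 | alternative 3 | 6-hydroxy-7-methoxy-2,2-dimethyl-tetrahydro-1,3-benzodioxol-4-one (2-deoxyinosose; C3 hydroxyl free, C4 methyl ether, C5/C6 acetonide, configured as in 17) | O=C1C[C@H](O)[C@H](OC)[C@@H]2[C@H]1OC(C)(C)O2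
A6 | alternative 3 | methyl 6-deoxy-3,4-O-isopropylidene-2-O-methyl-β-L-arabino-hex-5-enopyranoside (from D-galactose) | CO[C@H]1OC(=C)[C@@H]2OC(C)(C)O[C@@H]2[C@H]1OC
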